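## Retrosynthetic overview

Benzofuran numbering is used throughout: O1, C2, C3, C3a, C4–C7, C7a.

1. The strategy rests on C2, the one carbon of the dihydrofuran ring (O1–C2–C3–C3a–C7a) that is bonded to O1, to C3 and to the carbinol side chain. Cutting O1–C2 and C2–C3 leads to a C3a-methylene o-quinone methide whose only free oxygen is the one on C7a, and to a one-carbon acetonyl sulfonium ylide ([4+1]).
2. The tertiary carbinol comes from chelation-controlled addition of homoprenylmagnesium bromide to the C2 acetyl group. The C7 isobutyryl group comes from directed lithiation between O1 and the C6 OMOM group.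
3. The quaternary centres are made last, on the free acylphloroglucinol. C5 is set by Pd-catalysed prenylation of the O4,O6-dianion. C7 is not alkylated directly, because the acyl-bearing carbon is the least nucleophilic terminus of the vinylogous acid; instead O4 is prenylated and the prenyl group is relayed by Claisen (to C3a) and Cope (to C7) rearrangement.
4. Ring order: the benzene ring is bought (2-methylresorcinol), the dihydrofuran ring closes in the key step, and the carbocycle is dearomatised at the end.

Key step: step 9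

Assumption: the absolute sense of induction in steps 9 and 13 is set by the reagent, whose enantiomer is chosen by trial: the trans-2,5-dimethylthiolane (from the corresponding hexane-2,5-diol) that gives (S)-15 in step 9, the ligand that gives (5R)-24 in step 13.

## Route

Step 1
Reactants: 1 2-methylbenzene-1,3-diol
Product: 2 1,3-bis(methoxymethoxy)-2-methylbenzene
Conditions: MOMCl (2.5 equiv), i-Pr2NEt (3 equiv), CH2Cl2, 0 °C → rt
Reagents that add atoms: chloromethyl methyl ether, COCCl
Why: O-alkylation of both phenols with an α-chloro ether under amine base (MOM protection), chosen because MOM ethers survive the later base, hydride, Grignard and organolithium steps and direct the lithiation of step 11.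

Step 2
Reactants: 2 1,3-bis(methoxymethoxy)-2-methylbenzene
Product: 3 2-[3,5-bis(methoxymethoxy)-4-methylphenyl]-4,4,5,5-tetramethyl-1,3,2-dioxaborolane
Conditions: [Ir(OMe)(cod)]2 (1.5 mol%), dtbpy (3 mol%), B2pin2 (1.0 equiv), THF, 80 °C
Reagents that add atoms: bis(pinacolato)diboron, CC1(C)OB(OC1(C)C)B1OC(C)(C)C(C)(C)O1
Why: Iridium-catalysed aromatic C–H borylation is sterically controlled and should go to the only ring C–H without an ortho substituent, the one para to the methyl group.

Step 3
Reactants: 3 2-[3,5-bis(methoxymethoxy)-4-methylphenyl]-4,4,5,5-tetramethyl-1,3,2-dioxaborolane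
Product: 4 3,5-bis(methoxymethoxy)-4-methylphenol
Conditions: H2O2 (30% aq.), NaOH, THF, 0 °C → rt
Reagents that add atoms: hydrogen peroxide, OO
Why: Oxidation of the aryl boronate with basic peroxide (aryl shift from boron to oxygen, then hydrolysis) should give the symmetric phenol, whose two ortho positions are equivalent.

Step 4
Reactants: 4 3,5-bis(methoxymethoxy)-4-methylphenol
Product: 5 6-hydroxy-2,4-bis(methoxymethoxy)-3-methylbenzaldehyde
Conditions: MgCl2 (2 equiv), Et3N (4 equiv), (CH2O)n (6 equiv), MeCN, 80 °C; aq. NH4Cl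
Reagents that add atoms: paraformaldehyde (as formaldehyde), C=O
Why: Magnesium-mediated ortho-formylation of a phenol (Casnati–Skattebøl reaction), in which the magnesium phenoxide delivers formaldehyde to the ortho carbon and a second formaldehyde oxidises the benzylic alkoxide; the two ortho positions are equivalent, so one aldehyde is possible, and the hydrogen-bonded product should resist a second formylation.

Step 5
Reactants: 5 6-hydroxy-2,4-bis(methoxymethoxy)-3-methylbenzaldehyde
Product: 6 2-(hydroxymethyl)-3,5-bis(methoxymethoxy)-4-methylphenol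
Conditions: NaBH4 (1.0 equiv), THF/MeOH 4:1, 0 °C, short reaction time; pH 7 buffer
Reagents that add atoms: none
Why: Borohydride reduction of the aldehyde, run cold and briefly because this electron-rich salicyl alcohol loses water easily, which is the property used in step 9, so it should be used at once.

Step 6
Reactants: 7 hexane-2,5-diol (one enantiomer of the C2-symmetric isomer)
Product: 8 hexane-2,5-diyl dimethanesulfonate (C2-symmetric isomer)
Conditions: MsCl (2.4 equiv), Et3N (3 equiv), CH2Cl2, 0 °C
Reagents that add atoms: methanesulfonyl chloride, CS(=O)(=O)Cl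
Why: Sulfonylation of both secondary alcohols at oxygen, which leaves the two stereocentres untouched.

Step 7
Reactants: 8 hexane-2,5-diyl dimethanesulfonate (C2-symmetric isomer)
Product: 9 trans-2,5-dimethylthiolane
Conditions: Na2S·9H2O (1.2 equiv), DMSO, rt; distillation
Reagents that add atoms: sodium sulfide, [Na+].[Na+].[S-2]
Why: Double SN2 displacement by sulfide, first intermolecular and then 5-exo-tet, inverts both centres and should give the C2-symmetric trans-thiolane.

Step 8
Reactants: 9 trans-2,5-dimethylthiolane; 10 1-chloropropan-2-one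
Product: 11 trans-2,5-dimethyl-1-(2-oxopropyl)thiolan-1-ium chloride
Conditions: 10 (2 equiv), NaI (10 mol%), acetone, 40 °C; trituration with Et2O
Reagents that add atoms: none
Why: S-alkylation of the sulfide by the α-halo ketone, speeded by iodide through Finkelstein exchange; because the thiolane is C2-symmetric, sulfur is not a stereocentre and a single sulfonium salt should form.

Step 9
Reactants: 6 2-(hydroxymethyl)-3,5-bis(methoxymethoxy)-4-methylphenol; 11 trans-2,5-dimethyl-1-(2-oxopropyl)thiolan-1-ium chloride
Product: 15 1-[(2S)-4,6-bis(methoxymethoxy)-5-methyl-2,3-dihydro-1-benzofuran-2-yl]ethan-1-one, via sulfonium ylide 12 (not isolated), via o-quinone methide 13 (not isolated), via phenoxide betaine 14 (not isolated)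
Conditions: 11 (1.5 equiv, as whichever enantiomer delivers (S)-15), Cs2CO3 (1.5 equiv), 4 Å MS, CH2Cl2, 0 °C, 30 min; then 6 added over 3 h, 0 °C → rt; cold pH 7 buffer
Reagents that add atoms: none
Why: Carbonate converts 11 into the acetyl-stabilised ylide 12, and the alkoxy donors ortho and para to the benzylic carbon let 6 lose water under these mild conditions to give o-quinone methide 13; the ylide carbon adds to the exocyclic methylene (C2–C3), the ring re-aromatises as phenoxide betaine 14, and the phenoxide displaces the thiolane at the same carbon (O1–C2). The closest known reaction type is the formal [4+1] annulation of o-quinone methides with sulfonium ylides to 2-substituted 2,3-dihydrobenzofurans, chiral-sulfide variants included. The dihydrofuran ring closes 5-exo-tet, with the sulfide leaving anti to the incoming oxygen. C2 is the only new stereocentre: the C2–H of 14 lies between sulfonium and carbonyl and exchanges fast, so the two epimers of 14 interconvert, and the C2-symmetric thiolanium lets the epimer cyclise faster whose acetyl group, held in the plane perpendicular to the O···C···S axis, avoids the ring methyl syn to the side chain; the enantiomer of 11 decides which epimer this is, and is chosen to give (S)-15 after inversion. No regiocontrol is needed because the oxygen on C7a is the only unprotected one. Self-condensation of 13 is held back by adding 6 slowly to excess ylide, and epimerisation of the α-aryloxy ketone by using no base stronger than carbonate and the ylide and quenching cold at pH 7.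

Step 10
Reactants: 15 1-[(2S)-4,6-bis(methoxymethoxy)-5-methyl-2,3-dihydro-1-benzofuran-2-yl]ethan-1-one; 16 5-bromo-2-methylpent-2-ene
Product: 18 (2S)-2-[(2S)-4,6-bis(methoxymethoxy)-5-methyl-2,3-dihydro-1-benzofuran-2-yl]-6-methylhept-5-en-2-ol, via homoprenylmagnesium bromide 17 (not isolated)
Conditions: 16, Mg, Et2O, reflux (gives 17); 15, MgBr2·OEt2 (1.5 equiv), CH2Cl2, −78 °C, then 17 (2 equiv), −78 °C; aq. NH4Cl
Reagents that add atoms: none
Why: Grignard addition under Cram chelation control, in which magnesium bridges O1 and the carbonyl oxygen in a five-membered chelate and the homoprenyl group adds to the carbonyl face on the side of the C2–H, anti to C3, which should give the (S)-carbinol (O1 and OH syn), while the low temperature and weakly coordinating solvent keep addition ahead of enolisation at C2.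

Step 11
Reactants: 18 (2S)-2-[(2S)-4,6-bis(methoxymethoxy)-5-methyl-2,3-dihydro-1-benzofuran-2-yl]-6-methylhept-5-en-2-ol; 19 N-methoxy-N,2-dimethylpropanamide
Product: 21 1-[(2S)-2-[(2S)-2-hydroxy-6-methylhept-5-en-2-yl]-4,6-bis(methoxymethoxy)-5-methyl-2,3-dihydro-1-benzofuran-7-yl]-2-methylpropan-1-one, via dilithiated alkoxide 20 (not isolated)
Conditions: n-BuLi (2.4 equiv), TMEDA (2.4 equiv), THF, −20 → 0 °C; then 19 (1.5 equiv), −78 → 0 °C; aq. NH4Cl
Reagents that add atoms: none
Why: Directed ortho-metalation followed by Weinreb ketone synthesis: once the alkoxide has formed, butyllithium should remove the only aromatic proton, which lies between O1 and the C6 OMOM group, and the aryllithium forms a stable tetrahedral adduct with the Weinreb amide that gives the ketone only on work-up, so neither over-addition nor acylation of the alkoxide is expected.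

Step 12
Reactants: 21 1-[(2S)-2-[(2S)-2-hydroxy-6-methylhept-5-en-2-yl]-4,6-bis(methoxymethoxy)-5-methyl-2,3-dihydro-1-benzofuran-7-yl]-2-methylpropan-1-one
Product: 22 1-[(2S)-4,6-dihydroxy-2-[(2S)-2-hydroxy-6-methylhept-5-en-2-yl]-5-methyl-2,3-dihydro-1-benzofuran-7-yl]-2-methylpropan-1-one
Conditions: HCl (0.5 M in MeOH), 0 °C → rt; NaHCO3
Reagents that add atoms: none
Why: Acid-catalysed acetal exchange with methanol should remove both aryl MOM ethers, the one ortho to the ketone first, under dilute conditions near room temperature of the kind that prenyl-type alkenes and tertiary alcohols normally tolerate.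

Step 13
Reactants: 22 1-[(2S)-4,6-dihydroxy-2-[(2S)-2-hydroxy-6-methylhept-5-en-2-yl]-5-methyl-2,3-dihydro-1-benzofuran-7-yl]-2-methylpropan-1-one; 23 3-methylbut-2-en-1-yl acetate
Product: 24 (2S,5R)-6-hydroxy-2-[(2S)-2-hydroxy-6-methylhept-5-en-2-yl]-5-methyl-5-(3-methylbut-2-en-1-yl)-7-(2-methylpropanoyl)-2,3-dihydro-1-benzofuran-4(5H)-one
Conditions: LiHMDS (2.1 equiv), THF, −78 °C; Pd2(dba)3·CHCl3 (2.5 mol%), DACH-phenyl Trost ligand (7.5 mol%, one enantiomer, selected for (5R)-24), 23 (1.1 equiv), −20 → 0 °C; aq. NH4Cl
Reagents that add atoms: none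
Why: Palladium-catalysed asymmetric allylic alkylation with dearomatisation (Tsuji–Trost reaction): the dianion of 22 should attack the CH2 terminus of the π-prenyl complex through C5, the only ring carbon flanked by two oxyanions, O-prenylation being reversible under Pd(0), and because C5 is remote from C2 its configuration is set by the chiral ligand (reagent control) to the C5 arrangement of the target, which is (5R) in the tautomer drawn.

Step 14
Reactants: 24 (2S,5R)-6-hydroxy-2-[(2S)-2-hydroxy-6-methylhept-5-en-2-yl]-5-methyl-5-(3-methylbut-2-en-1-yl)-7-(2-methylpropanoyl)-2,3-dihydro-1-benzofuran-4(5H)-one; 25 3-methylbut-2-en-1-ol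
Product: 26 (2S,5S)-2-[(2S)-2-hydroxy-6-methylhept-5-en-2-yl]-5-methyl-5-(3-methylbut-2-en-1-yl)-4-[(3-methylbut-2-en-1-yl)oxy]-7-(2-methylpropanoyl)-2,3-dihydro-1-benzofuran-6(5H)-one
Conditions: 25 (1.3 equiv), PPh3 (1.3 equiv), DIAD (1.3 equiv), THF, 0 °C → rt
Reagents that add atoms: none
Why: Mitsunobu etherification of a vinylogous acid, in which the hard alkoxyphosphonium electrophile reacts at oxygen and not at carbon, and the O6/isobutyryl oxygens, tied up as a chelating β-diketonate pocket, should leave the vinylogous oxygen O4 as the accessible nucleophile, while the tertiary alcohol is inert and no stereocentre is formed.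

Step 15
Reactants: 26 (2S,5S)-2-[(2S)-2-hydroxy-6-methylhept-5-en-2-yl]-5-methyl-5-(3-methylbut-2-en-1-yl)-4-[(3-methylbut-2-en-1-yl)oxy]-7-(2-methylpropanoyl)-2,3-dihydro-1-benzofuran-6(5H)-one
Product: 28 (2S,5S,7S)-2-[(2S)-2-hydroxy-6-methylhept-5-en-2-yl]-5-methyl-5,7-bis(3-methylbut-2-en-1-yl)-7-(2-methylpropanoyl)-2,3-dihydro-1-benzofuran-4,6(5H,7H)-dione, via C3a-dimethylallyl dione 27 (not isolated)
Conditions: toluene (0.02 M), 110 °C, sealed tube, argon, dark
Reagents that add atoms: none
Why: Tandem Claisen–Cope (para-Claisen type) rearrangement: the allyl vinyl ether O4–C4=C3a should deliver a 1,1-dimethylallyl group to C3a on the ring face anti to the C2 side chain and syn to the smaller C5 methyl, and the resulting 1,5-diene (C7=C7a–C3a–CMe2–CH=CH2) should then undergo a suprafacial Cope shift that relieves the adjacent quaternary carbons and places a linear prenyl group on the same face of C7, so the (7S) centre is set by relay from C2 and C5 under neutral conditions that spare the base-labile C7 acyl group.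

## Compound list

1 | 2-methylbenzene-1,3-diol (2-methylresorcinol) | Cc1c(O)cccc1O | starting material
2 | 1,3-bis(methoxymethoxy)-2-methylbenzene | COCOc1cccc(OCOC)c1C | intermediate
3 | 2-[3,5-bis(methoxymethoxy)-4-methylphenyl]-4,4,5,5-tetramethyl-1,3,2-dioxaborolane | COCOc1cc(B2OC(C)(C)C(C)(C)O2)cc(OCOC)c1C | intermediate
4 | 3,5-bis(methoxymethoxy)-4-methylphenol | COCOc1cc(O)cc(OCOC)c1C | intermediate
5 | 6-hydroxy-2,4-bis(methoxymethoxy)-3-methylbenzaldehyde | COCOc1cc(O)c(C=O)c(OCOC)c1C | intermediate
6 | 2-(hydroxymethyl)-3,5-bis(methoxymethoxy)-4-methylphenol | COCOc1cc(O)c(CO)c(OCOC)c1C | intermediate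
7 | hexane-2,5-diol (one enantiomer of the C2-symmetric isomer; the SMILES of 7–9, 11, 12 and 14 omit the configuration of the diol and thiolane stereocentres) | CC(O)CCC(C)O | starting material
8 | hexane-2,5-diyl dimethanesulfonate (C2-symmetric isomer) | CC(OS(C)(=O)=O)CCC(C)OS(C)(=O)=O | intermediate
9 | trans-2,5-dimethylthiolane | CC1CCC(C)S1 | intermediate
10 | 1-chloropropan-2-one (chloroacetone) | CC(=O)CCl | starting material
11 | trans-2,5-dimethyl-1-(2-oxopropyl)thiolan-1-ium chloride | CC1CCC(C)[S+]1CC(C)=O.[Cl-] | intermediate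
12 | acetonylide of trans-2,5-dimethylthiolane | CC1CCC(C)[S+]1[CH-]C(C)=O | intermediate
13 | 3,5-bis(methoxymethoxy)-4-methyl-6-methylidenecyclohexa-2,4-dien-1-one | C=C1C(=O)C=C(OCOC)C(C)=C1OCOC | intermediate
14 | 2-{(2R)-2-[trans-2,5-dimethylthiolan-1-ium-1-yl]-3-oxobutyl}-3,5-bis(methoxymethoxy)-4-methylphenolate (reactive epimer of the betaine) | CC(=O)[C@@H](Cc1c([O-])cc(OCOC)c(C)c1OCOC)[S+]1C(C)CCC1C | intermediate
15 | 1-[(2S)-4,6-bis(methoxymethoxy)-5-methyl-2,3-dihydro-1-benzofuran-2-yl]ethan-1-one | CC(=O)[C@@H]1Cc2c(O1)cc(OCOC)c(C)c2OCOC | intermediate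
16 | 5-bromo-2-methylpent-2-ene | CC(C)=CCCBr | starting material
17 | (4-methylpent-3-en-1-yl)magnesium bromide | CC(C)=CCC[Mg]Br | intermediate
18 | (2S)-2-[(2S)-4,6-bis(methoxymethoxy)-5-methyl-2,3-dihydro-1-benzofuran-2-yl]-6-methylhept-5-en-2-ol | CC(C)=CCC[C@](C)(O)[C@@H]1Cc2c(O1)cc(OCOC)c(C)c2OCOC | intermediate
19 | N-methoxy-N,2-dimethylpropanamide | CON(C)C(=O)C(C)C | starting material
20 | 7-lithio derivative of the lithium alkoxide of 18 | CC(C)=CCC[C@](C)(O[Li])[C@@H]1Cc2c(O1)c([Li])c(OCOC)c(C)c2OCOC | intermediate
21 | 1-[(2S)-2-[(2S)-2-hydroxy-6-methylhept-5-en-2-yl]-4,6-bis(methoxymethoxy)-5-methyl-2,3-dihydro-1-benzofuran-7-yl]-2-methylpropan-1-one | CC(C)=CCC[C@](C)(O)[C@@H]1Cc2c(O1)c(C(=O)C(C)C)c(OCOC)c(C)c2OCOC | intermediate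
22 | 1-[(2S)-4,6-dihydroxy-2-[(2S)-2-hydroxy-6-methylhept-5-en-2-yl]-5-methyl-2,3-dihydro-1-benzofuran-7-yl]-2-methylpropan-1-one | CC(C)=CCC[C@](C)(O)[C@@H]1Cc2c(O1)c(C(=O)C(C)C)c(O)c(C)c2O | intermediate
23 | 3-methylbut-2-en-1-yl acetate (prenyl acetate) | CC(C)=CCOC(C)=O | starting material
24 | (2S,5R)-6-hydroxy-2-[(2S)-2-hydroxy-6-methylhept-5-en-2-yl]-5-methyl-5-(3-methylbut-2-en-1-yl)-7-(2-methylpropanoyl)-2,3-dihydro-1-benzofuran-4(5H)-one | CC(C)=CCC[C@](C)(O)[C@@H]1CC2=C(O1)C(C(=O)C(C)C)=C(O)[C@@](C)(CC=C(C)C)C2=O | intermediate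
25 | 3-methylbut-2-en-1-ol (prenol) | CC(C)=CCO | starting material
26 | (2S,5S)-2-[(2S)-2-hydroxy-6-methylhept-5-en-2-yl]-5-methyl-5-(3-methylbut-2-en-1-yl)-4-[(3-methylbut-2-en-1-yl)oxy]-7-(2-methylpropanoyl)-2,3-dihydro-1-benzofuran-6(5H)-one | CC(C)=CCC[C@](C)(O)[C@@H]1CC2=C(OCC=C(C)C)[C@](C)(CC=C(C)C)C(=O)C(C(=O)C(C)C)=C2O1 | intermediate
27 | (2S,3aR,5S)-2-[(2S)-2-hydroxy-6-methylhept-5-en-2-yl]-5-methyl-3a-(2-methylbut-3-en-2-yl)-5-(3-methylbut-2-en-1-yl)-7-(2-methylpropanoyl)-3,3a-dihydro-1-benzofuran-4,6(2H,5H)-dione | CC(C)=CCC[C@](C)(O)[C@@H]1C[C@]2(C(C)(C)C=C)C(=O)[C@](C)(CC=C(C)C)C(=O)C(C(=O)C(C)C)=C2O1 | intermediate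
28 | (2S,5S,7S)-2-[(2S)-2-hydroxy-6-methylhept-5-en-2-yl]-5-methyl-5,7-bis(3-methylbut-2-en-1-yl)-7-(2-methylpropanoyl)-2,3-dihydro-1-benzofuran-4,6(5H,7H)-dione | CC(C)=CCC[C@](C)(O)[C@@H]1CC2=C(O1)[C@@](CC=C(C)C)(C(=O)C(C)C)C(=O)[C@@](C)(CC=C(C)C)C2=O | target

## Step count and risks

Total step count: 15. Longest linear sequence: 12 steps (steps 1–5 and 9–15); the sulfonium branch (steps 6–8) joins at step 9.

Steps most likely to fail:

1. Step 9 (key step). The quinone methide may be consumed by self-condensation (attack by the free aromatic position of a second molecule) before the ylide adds. The two betaine epimers may close at similar rates, so that C2 forms with low selectivity, and the α-aryloxy ketone may epimerise under the basic conditions. Fallback, from 4 back to 15: the sodium phenoxide of 4 is C-alkylated at its ortho position in toluene with the known C5 reagent (E)-4-bromo-2-methylbut-2-en-1-yl acetate to give (2E)-4-[6-hydroxy-2,4-bis(methoxymethoxy)-3-methylphenyl]-2-methylbut-2-en-1-yl acetate F1. Intramolecular palladium-catalysed asymmetric allylic etherification of F1 (Pd2(dba)3, Trost ligand, 5-exo attack of the phenol on the π-allyl complex) should give (2S)-4,6-bis(methoxymethoxy)-5-methyl-2-(prop-1-en-2-yl)-2,3-dihydro-1-benzofuran F2. Oxidative cleavage of the isopropenyl group (cat. OsO4, NaIO4, 2,6-lutidine) then leads to 15.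

2. Step 13. The chiral palladium complex may not tell the two faces of C5 apart well enough, since the two flanks of C5 differ only beyond the oxygen atoms; alkylation at C3a may also intrude if the dianion is not fully formed. Fallback, from 22 back to 24: 22 is alkylated as its dianion with prenyl bromide in aqueous KOH without any chiral catalyst, the classical conditions for C-alkylation between two phenoxide oxygens. This should give 24 together with its C5 epimer, (2S,5S)-6-hydroxy-2-[(2S)-2-hydroxy-6-methylhept-5-en-2-yl]-5-methyl-5-(3-methylbut-2-en-1-yl)-7-(2-methylpropanoyl)-2,3-dihydro-1-benzofuran-4(5H)-one F3, and the two are separated by chromatography; stereocontrol at C5 is given up in exchange for a reliable bond formation.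

3. Step 14. Alkylation may take place on the wrong oxygen (O6 or the acyl oxygen), from which the Claisen–Cope relay would end at C3a, or directly at carbon. Fallback, from 22 to 28: the prenyl ether is made at the aromatic stage (K2CO3, prenyl bromide, acetone), where the non-chelated hydroxyl para to the acyl group should react selectively, to give 1-[(2S)-6-hydroxy-2-[(2S)-2-hydroxy-6-methylhept-5-en-2-yl]-5-methyl-4-[(3-methylbut-2-en-1-yl)oxy]-2,3-dihydro-1-benzofuran-7-yl]-2-methylpropan-1-one F4. Heating F4 (N,N-diethylaniline, 150 °C) should bring about the aromatic para-Claisen–Cope rearrangement (O4 to C3a or C5, then to C7), which after tautomerisation gives (2S,7S)-6-hydroxy-2-[(2S)-2-hydroxy-6-methylhept-5-en-2-yl]-5-methyl-7-(3-methylbut-2-en-1-yl)-7-(2-methylpropanoyl)-2,3-dihydro-1-benzofuran-4(7H)-one F5. C-prenylation of the 2-methyl-1,3-dione unit of F5 at C5 (Pd(PPh3)4, prenyl acetate, Cs2CO3, THF) then leads to 28. In this order C7 is set in the Cope step and C5 last, under 1,3-induction from C7, which is expected to be weaker than the relay of step 15, so C5 epimers might have to be separated.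

Further compounds
F1 | step 9 | (2E)-4-[6-hydroxy-2,4-bis(methoxymethoxy)-3-methylphenyl]-2-methylbut-2-en-1-yl acetate | COCOc1cc(O)c(C/C=C(\C)COC(C)=O)c(OCOC)c1C
F2 | step 9 | (2S)-4,6-bis(methoxymethoxy)-5-methyl-2-(prop-1-en-2-yl)-2,3-dihydro-1-benzofuran | CC(=C)[C@@H]1Cc2c(O1)cc(OCOC)c(C)c2OCOC
F3 | step 13 | (2S,5S)-6-hydroxy-2-[(2S)-2-hydroxy-6-methylhept-5-en-2-yl]-5-methyl-5-(3-methylbut-2-en-1-yl)-7-(2-methylpropanoyl)-2,3-dihydro-1-benzofuran-4(5H)-one | CC(C)=CCC[C@](C)(O)[C@@H]1CC2=C(O1)C(C(=O)C(C)C)=C(O)[C@](C)(CC=C(C)C)C2=O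
F4 | step 14 | 1-[(2S)-6-hydroxy-2-[(2S)-2-hydroxy-6-methylhept-5-en-2-yl]-5-methyl-4-[(3-methylbut-2-en-1-yl)oxy]-2,3-dihydro-1-benzofuran-7-yl]-2-methylpropan-1-one | CC(C)=CCC[C@](C)(O)[C@@H]1Cc2c(O1)c(C(=O)C(C)C)c(O)c(C)c2OCC=C(C)C
F5 | step 14 | (2S,7S)-6-hydroxy-2-[(2S)-2-hydroxy-6-methylhept-5-en-2-yl]-5-methyl-7-(3-methylbut-2-en-1-yl)-7-(2-methylpropanoyl)-2,3-dihydro-1-benzofuran-4(7H)-one | CC(C)=CCC[C@](C)(O)[C@@H]1CC2=C(O1)[C@@](CC=C(C)C)(C(=O)C(C)C)C(O)=C(C)C2=O
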